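**Retrosynthetic overview**
1. Cut the central CH2–CH2 bond: a primary radical on the oxepane–cyclohexane half (fragment 2) adds under visible light to the exocyclic enone of the hydroazulene half (fragment 1); a final MeLi addition makes the seven-ring carbinol.
2. Fragment 1 from (R)-carvone: α'-allylation, ring-closing metathesis (cyclopentene first), enone transposition, one-carbon ring expansion (seven-membered ring second), conjugate methylation and Saegusa oxidation.
3. Fragment 2 from (1S,2S,4R)-limonene-1,2-diol: the cyclohexane and two stereocentres are bought; the quaternary carbon comes from two alkylations, isopropenyl becomes OH (Criegee), and the oxepane is closed last by 7-endo epoxide opening.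
4. Ring order: cyclopentene, cycloheptenone (fragment 1); cyclohexane (bought), oxepane (fragment 2); then union.

Assumption: the target is made exactly as drawn in the SMILES, and (R)-carvone and (1S,2S,4R)-limonene-1,2-diol (the hydrolysis product of (R)-limonene oxide) are bought as such.

**Fragment 1**

Step 1
Reactants: 1 (R)-carvone
Product: 2 trans-6-allylcarvone
Conditions: LiN(iPr)2, THF, −78 °C; allyl bromide, −78 to −20 °C
Reagents that add atoms: allyl bromide, C=CCBr
Why: Kinetic α'-enolate alkylation anti to the C-5 isopropenyl group gives mainly the trans epimer; the minor cis epimer converges in step 2.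

Step 2
Reactants: 2 trans-6-allylcarvone
Product: 4 cis-fused hydrindadienone, via trans-fused hydrindadienone 3 (not isolated)
Conditions: (H2IMes)(PCy3)Cl2Ru=CHPh (second-generation Grubbs catalyst, 5 mol%), CH2Cl2, 40 °C; then DBU (0.3 equiv), rt
Reagents that add atoms: none
Why: Ring-closing metathesis of allyl and isopropenyl makes the methylcyclopentene, and base epimerization at the α ring-fusion carbon funnels to the less strained cis-fused ketone, so the new centre is controlled by the carvone centre.

Step 3
Reactants: 4 cis-fused hydrindadienone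
Product: 5 tertiary allylic alcohol
Conditions: MeLi, CeCl3, THF, −78 °C
Reagents that add atoms: methyllithium, [Li]C
Why: Organocerium 1,2-addition to the enone carbonyl; the new carbinol centre is lost in step 4, so its configuration does not matter.

Step 4
Reactants: 5 tertiary allylic alcohol
Product: 6 transposed 2,3-dimethyl enone
Conditions: [C5H5NH][CrO3Cl], 4 Å molecular sieves, CH2Cl2, rt
Reagents that add atoms: none
Why: Dauben–Michno oxidative 1,3-transposition of a tertiary allylic alcohol; the ring-fusion centres are untouched.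

Step 5
Reactants: 6 transposed 2,3-dimethyl enone
Product: 8 cycloheptenone, via α-silyl cycloheptenone 7 (not isolated)
Conditions: Me3SiCHN2, BF3·OEt2, CH2Cl2, −78 to −20 °C; then 1 M HCl, THF, rt
Reagents that add atoms: (trimethylsilyl)diazomethane, C[Si](C)(C)C=[N+]=[N-]
Why: Lewis-acid diazoalkane homologation (Tiffeneau–Demjanov type) in which the sp3 CH2 migrates in preference to the vinyl carbon, followed by protodesilylation; no stereocentre is involved.

Step 6
Reactants: 8 cycloheptenone
Product: 9 silyl enol ether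
Conditions: Me2CuLi (from MeLi and CuI), Me3SiCl, THF, −78 to −30 °C
Reagents that add atoms: lithium dimethylcuprate, [Li+].C[Cu-]C; chlorotrimethylsilane, C[Si](C)(C)Cl
Why: Silyl-chloride-accelerated Gilman conjugate addition makes the non-stereogenic gem-dimethyl carbon and fixes the enolate regiochemistry as the silyl enol ether.

Step 7
Reactants: 9 silyl enol ether
Product: 10 exo-methylene hydroazulenone
Conditions: Pd(OAc)2 (1.1 equiv), MeCN, rt
Reagents that add atoms: none
Why: Saegusa–Ito oxidation; β-hydride elimination can only occur toward the methyl group because the other β-carbon is quaternary, so only the exocyclic enone forms.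

**Fragment 2**

Step 8
Reactants: 11 (1S,2S,4R)-limonene-1,2-diol
Product: 12 hydroxy ketone
Conditions: (COCl)2, DMSO, CH2Cl2, −78 °C; Et3N, to 0 °C
Reagents that add atoms: none
Why: Swern oxidation of the secondary alcohol; the tertiary carbinol and the isopropenyl-bearing centre (both bought) are untouched.

Step 9
Reactants: 12 hydroxy ketone
Product: 13 methyl hydroxy ketone
Conditions: LiN(iPr)2 (2.2 equiv), THF, −78 to −40 °C; MeI
Reagents that add atoms: iodomethane, CI
Why: Alkylation of the alkoxide–enolate dianion, which can only form on the CH2 side because the other α-carbon is quaternary; the new centre is re-enolized in step 10.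

Step 10
Reactants: 13 methyl hydroxy ketone
Product: 14 homoprenyl methyl hydroxy ketone
Conditions: LiN(iPr)2 (2.2 equiv), THF/HMPA, −78 to 0 °C; 5-iodo-2-methylpent-2-ene
Reagents that add atoms: 5-iodo-2-methylpent-2-ene, CC(C)=CCCI
Why: Enolate alkylation anti to the adjacent pseudoaxial isopropenyl group sets the quaternary centre with the chain trans and the methyl cis to isopropenyl.

Step 11
Reactants: 14 homoprenyl methyl hydroxy ketone
Product: 15 epoxy ketone
Conditions: mCPBA (1.05 equiv), NaHCO3, CH2Cl2, −10 °C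
Reagents that add atoms: 3-chloroperbenzoic acid, OOC(=O)c1cccc(Cl)c1
Why: Prilezhaev epoxidation selective for the trisubstituted alkene over isopropenyl; both epoxide epimers are carried on because they converge in steps 15 and 16.

Step 12
Reactants: 15 epoxy ketone
Product: 17 epoxy acetate, via methoxy hydroperoxide 16 (not isolated)
Conditions: O3, CH2Cl2/MeOH 5:1, −78 °C; then Ac2O, Et3N, DMAP (cat.), 0 to 40 °C
Reagents that add atoms: ozone, [O-][O+]=O; methanol, CO
Why: Ozonolysis of the isopropenyl group in methanol and Criegee rearrangement replace the carbon substituent by acetoxy with retention at the migrating ring carbon.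

Step 13
Reactants: 17 epoxy acetate
Product: 19 oxepanol ketone, via hydroxy epoxide 18 (not isolated)
Conditions: K2CO3 (0.3 equiv), MeOH, 0 °C; then camphorsulfonic acid (10 mol%), CH2Cl2, 0 °C to rt
Reagents that add atoms: none
Why: Transesterification frees the ring alcohol (no α-hydrogen, so no elimination), which opens the epoxide at its tertiary carbon (acid-catalysed 7-endo etherification) to give the trans-fused 2,2-dimethyloxepane.

Step 14
Reactants: 19 oxepanol ketone
Product: 21 methylidene diol, via β-hydroxysilane 20 (not isolated)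
Conditions: Me3SiCH2Li (5 equiv), CeCl3, THF, −78 to 0 °C; aq. NH4Cl; then KH, THF, 0 to 50 °C
Reagents that add atoms: (trimethylsilyl)methyllithium, [Li]C[Si](C)(C)C
Why: Peterson olefination, chosen because the ketone is non-enolizable and flanked by two fully substituted carbons.

Step 15
Reactants: 21 methylidene diol
Product: 22 oxepanone
Conditions: Dess–Martin periodinane, NaHCO3, CH2Cl2, 0 °C to rt
Reagents that add atoms: none
Why: Dess–Martin oxidation of the only secondary alcohol removes the uncontrolled oxepane carbinol centre.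

Step 16
Reactants: 22 oxepanone
Product: 23 (3R)-methylidene diol
Conditions: NaBH4, MeOH, −20 °C
Reagents that add atoms: none
Why: Substrate-controlled hydride reduction of the ring-locked 2,2-dimethyloxepan-3-one is expected to give the (3R) alcohol of the natural series; this face selectivity is the least certain of the routine steps, and the wrong epimer can be recycled through step 15.

**Union and completion**

Step 17
Reactants: 23 (3R)-methylidene diol; 10 exo-methylene hydroazulenone
Product: 25 coupled ketone, via alkylcatecholborane 24 (not isolated)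
Conditions: catecholborane (4 equiv), N,N-dimethylacetamide (20 mol%), CH2Cl2, 40 °C; t-BuOH; then 10 (1.0 equiv), 4CzIPN (2 mol%), DMAP (1.2 equiv), MeOH (5 equiv), DMF, 450 nm LED, 25 °C; aq. NH4Cl
Reagents that add atoms: none
Why: Proposed new method: anti-Markovnikov hydroboration puts boron on the CH2 and delivers H to the ring carbon from the face opposite the flanking axial methyl and oxygen; the DMAP-bound alkylboron is oxidized by the excited photocatalyst to a primary radical, which adds to the enone CH2 (Giese addition), and the resulting enolate is protonated from the convex face to place the chain cis to the cyclopentene; the closest known reactions are Lewis-base-assisted photoredox Giese additions of boronic esters and the oxygen-initiated conjugate addition of B-alkylcatecholboranes to enones.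

Step 18
Reactants: 25 coupled ketone
Product: 26 target CNP0214586.1
Conditions: MeLi (6 equiv), CeCl3, THF, −78 °C
Reagents that add atoms: methyllithium, [Li]C
Why: Organocerium 1,2-addition from the convex face, anti to the adjacent side chain, is expected to give the tertiary alcohol with OH cis to the chain without epimerizing the α-centre.

**Compound list**
1 | (R)-carvone, (5R)-2-methyl-5-(prop-1-en-2-yl)cyclohex-2-en-1-one | CC1=CC[C@H](CC1=O)C(C)=C | starting material
2 | (5R,6S)-2-methyl-5-(prop-1-en-2-yl)-6-(prop-2-en-1-yl)cyclohex-2-en-1-one (allyl trans to isopropenyl) | C=CC[C@H]1[C@H](C(C)=C)CC=C(C)C1=O | intermediate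
3 | (3aR,7aS)-3,6-dimethyl-1,3a,4,7a-tetrahydro-7H-inden-7-one (trans-fused) | CC1=CC[C@H]2[C@H]1CC=C(C)C2=O | intermediate
4 | (3aR,7aR)-3,6-dimethyl-1,3a,4,7a-tetrahydro-7H-inden-7-one (cis-fused) | CC1=CC[C@@H]2[C@H]1CC=C(C)C2=O | intermediate
5 | (3aR,7aR)-3,6,7-trimethyl-3a,4,7,7a-tetrahydro-1H-inden-7-ol (cis-fused, carbinol epimers) | CC1=CC[C@@H]2[C@H]1CC=C(C)C2(C)O | intermediate
6 | (3aR,7aR)-3,6,7-trimethyl-1,3a,4,7a-tetrahydro-5H-inden-5-one (cis-fused) | CC1=CC[C@@H]2[C@H]1CC(=O)C(C)=C2C | intermediate
7 | (3aR,8aR)-3,7,8-trimethyl-5-(trimethylsilyl)-3a,4,5,8a-tetrahydroazulen-6(1H)-one (silyl epimers) | CC1=CC[C@@H]2[C@H]1CC([Si](C)(C)C)C(=O)C(C)=C2C | intermediate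
8 | (3aR,8aR)-3,7,8-trimethyl-3a,4,5,8a-tetrahydroazulen-6(1H)-one (cis-fused) | CC1=CC[C@@H]2[C@H]1CCC(=O)C(C)=C2C | intermediate
9 | trimethyl{[(3aR,8aR)-3,7,8,8-tetramethyl-1,3a,4,5,8,8a-hexahydroazulen-6-yl]oxy}silane | CC1=CC[C@@H]2[C@H]1CCC(O[Si](C)(C)C)=C(C)C2(C)C | intermediate
10 | (3aR,8aR)-3,8,8-trimethyl-7-methylidene-3a,4,5,7,8,8a-hexahydroazulen-6(1H)-one (cis-fused) | CC1=CC[C@@H]2[C@H]1CCC(=O)C(=C)C2(C)C | intermediate
11 | (1S,2S,4R)-1-methyl-4-(prop-1-en-2-yl)cyclohexane-1,2-diol | O[C@H]1C[C@H](C(C)=C)CC[C@]1(C)O | starting material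
12 | (2S,5R)-2-hydroxy-2-methyl-5-(prop-1-en-2-yl)cyclohexan-1-one | O=C1C[C@H](C(C)=C)CC[C@]1(C)O | intermediate
13 | 2-hydroxy-2,6-dimethyl-5-(prop-1-en-2-yl)cyclohexan-1-one (2-OH cis to isopropenyl, C-6 epimers) | O=C1C(C)[C@H](C(C)=C)CC[C@]1(C)O | intermediate
14 | 2-hydroxy-2,6-dimethyl-6-(4-methylpent-3-en-1-yl)-5-(prop-1-en-2-yl)cyclohexan-1-one (chain trans, 6-methyl and 2-OH cis to isopropenyl) | O=C1[C@@](C)(CCC=C(C)C)[C@H](C(C)=C)CC[C@]1(C)O | intermediate
15 | 6-[2-(3,3-dimethyloxiran-2-yl)ethyl]-2-hydroxy-2,6-dimethyl-5-(prop-1-en-2-yl)cyclohexan-1-one (ring centres as in 14, epoxide epimers) | O=C1[C@@](C)(CCC2OC2(C)C)[C@H](C(C)=C)CC[C@]1(C)O | intermediate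
16 | 6-[2-(3,3-dimethyloxiran-2-yl)ethyl]-5-(2-hydroperoxy-2-methoxypropan-2-yl)-2-hydroxy-2,6-dimethylcyclohexan-1-one (ring centres as in 14) | O=C1[C@@](C)(CCC2OC2(C)C)[C@H](C(C)(OC)OO)CC[C@]1(C)O | intermediate
17 | 2-[2-(3,3-dimethyloxiran-2-yl)ethyl]-4-hydroxy-2,4-dimethyl-3-oxocyclohexyl acetate (acetoxy in place of isopropenyl, retention) | O=C1[C@@](C)(CCC2OC2(C)C)[C@H](OC(C)=O)CC[C@]1(C)O | intermediate
18 | 6-[2-(3,3-dimethyloxiran-2-yl)ethyl]-2,5-dihydroxy-2,6-dimethylcyclohexan-1-one (5-OH trans to chain, cis to 2-OH) | O=C1[C@@](C)(CCC2OC2(C)C)[C@H](O)CC[C@]1(C)O | intermediate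
19 | trans-fused 3,7-dihydroxy-2,2,5a,7-tetramethyloctahydro-1-benzoxepin-6(2H)-one (7-OH cis to 5a-methyl, C-3 epimers) | O=C1[C@@]2(C)CCC(O)C(C)(C)O[C@@H]2CC[C@]1(C)O | intermediate
20 | trans-fused 2,2,5a,7-tetramethyl-6-[(trimethylsilyl)methyl]decahydro-1-benzoxepine-3,6,7-triol (C-3 and C-6 epimers) | C[Si](C)(C)CC1(O)[C@@]2(C)CCC(O)C(C)(C)O[C@@H]2CC[C@]1(C)O | intermediate
21 | trans-fused 2,2,5a,7-tetramethyl-6-methylidenedecahydro-1-benzoxepine-3,7-diol (C-3 epimers) | C=C1[C@@]2(C)CCC(O)C(C)(C)O[C@@H]2CC[C@]1(C)O | intermediate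
22 | trans-fused 7-hydroxy-2,2,5a,7-tetramethyl-6-methylideneoctahydro-1-benzoxepin-3(2H)-one | C=C1[C@@]2(C)CCC(=O)C(C)(C)O[C@@H]2CC[C@]1(C)O | intermediate
23 | (3R,5aR,7S,9aR)-2,2,5a,7-tetramethyl-6-methylidenedecahydro-1-benzoxepine-3,7-diol | C=C1[C@@]2(C)CC[C@@H](O)C(C)(C)O[C@@H]2CC[C@]1(C)O | intermediate
24 | B-alkylcatecholborane of 23 (boron on the former methylidene carbon, ring H trans to 7-O, both hydroxyls as catechol borates) | c1ccc2OB(C[C@@H]3[C@@]4(C)CC[C@@H](OB5Oc6ccccc6O5)C(C)(C)O[C@@H]4CC[C@]3(C)OB3Oc4ccccc4O3)Oc2c1 | intermediate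
25 | coupled ketone: 10 carrying at its α-carbon the 2-(benzoxepin-6-yl)ethyl chain, chain cis to the cyclopentene ring | CC1=CC[C@@H]2[C@H]1CCC(=O)[C@H](CC[C@@H]1[C@@]3(C)CC[C@@H](O)C(C)(C)O[C@@H]3CC[C@]1(C)O)C2(C)C | intermediate
26 | CNP0214586.1 | CC1=CC[C@@H]2[C@H]1CC[C@](C)(O)[C@H](CC[C@@H]1[C@@]3(C)CC[C@@H](O)C(C)(C)O[C@@H]3CC[C@]1(C)O)C2(C)C | target

**Totals**
Total step count: 18. Longest linear sequence: 11 (steps 8 to 18).

**Three steps most likely to fail**

Step 5 (diazoalkane ring expansion of a conjugated, tetrasubstituted enone; addition may be slow and the vinyl carbon may compete in migration). Fallback, setting out from 6: kinetic α'-deprotonation with LiN(iPr)2 and Me3SiCl gives the silyl dienol ether F1. Et2Zn/CH2I2 cyclopropanates its electron-rich enol double bond to the siloxycyclopropane F2. FeCl3 in DMF opens this (Saegusa–Ito ring expansion) to the β-chloro cycloheptenone F3, and NaOAc in MeOH eliminates HCl to the cross-conjugated dienone F4. Conjugate reduction of the less hindered disubstituted enone with [(Ph3P)CuH]6 comes back to the route at 8.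

Step 10 (alkylation of a hindered, tetrasubstituted enolate with an unactivated iodide). Fallback, setting out from 13: DBU-catalysed Michael addition to acrolein, again anti to the isopropenyl group, gives the keto aldehyde F5. Wittig reaction of the aldehyde with Ph3P=C(CH3)2 (the hindered ketone does not react) comes back to the route at 14.

Step 17 (the proposed one-pot hydroboration and photochemical Giese coupling; the boron–carbon bond may not be oxidized, or excess borane may reduce the enone). Fallback by known chemistry, setting out from 23: hydroboration with BH3·THF followed by I2/NaOMe gives the primary iodide F6. F6 is then coupled with 10 by silyl-radical halogen-atom-transfer Giese addition ((Me3Si)3SiH, [Ir(dF(CF3)ppy)2(dtbbpy)]PF6, Na2CO3, dimethoxyethane, blue LED), which comes back to the route at 25.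

Further compounds
F1 | step 5 | trimethyl{[(3aS,7aR)-3,6,7-trimethyl-3a,7a-dihydro-1H-inden-5-yl]oxy}silane | CC1=CC[C@@H]2[C@H]1C=C(O[Si](C)(C)C)C(C)=C2C
F2 | step 5 | siloxycyclopropane from F1 (cyclopropane on the former enol double bond) | CC1=CC[C@@H]2[C@H]1C1CC1(O[Si](C)(C)C)C(C)=C2C
F3 | step 5 | (3aR,8aR)-4-chloro-3,7,8-trimethyl-3a,4,5,8a-tetrahydroazulen-6(1H)-one (chloride epimers) | CC1=CC[C@@H]2[C@H]1C(Cl)CC(=O)C(C)=C2C
F4 | step 5 | (3aR,8aR)-3,7,8-trimethyl-3a,8a-dihydroazulen-6(1H)-one | CC1=CC[C@@H]2[C@H]1C=CC(=O)C(C)=C2C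
F5 | step 10 | 3-[3-hydroxy-1,3-dimethyl-2-oxo-6-(prop-1-en-2-yl)cyclohexyl]propanal (ring centres as in 14) | O=C1[C@@](C)(CCC=O)[C@H](C(C)=C)CC[C@]1(C)O
F6 | step 17 | (3R,5aR,6R,7S,9aR)-6-(iodomethyl)-2,2,5a,7-tetramethyldecahydro-1-benzoxepine-3,7-diol | IC[C@@H]1[C@@]2(C)CC[C@@H](O)C(C)(C)O[C@@H]2CC[C@]1(C)O
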